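## Retrosynthetic overview
1. The last step closes two rings. An intramolecular Cr(II) γ-chloroallylation of the C7 aldehyde forms C6–C7 and the ten-membered ring. The C7 alkoxide then acylates itself on the C19 imide to give the γ-lactone. Cl, C6, C7 and the 5(16)-methylene all arrive in this step.
2. In the seco precursor, C8–C17 comes from an auxiliary-controlled Reformatsky addition to a C8 ketone. C9–C10 comes from a Hosomi–Sakurai reaction of a ring allylsilane, which also creates the 11(20)-methylene.
3. C2–C3 comes from a boron aldol with in situ syn reduction, using a five-carbon chloro-allylsilane ketone (C3–C6, C16).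
4. The cyclohexane, with quaternary C1, comes from an arene by asymmetric Birch reduction–methylation of a benzylsilane benzamide.
5. Ring order: the six-membered ring first (from the arene), then the ten-membered ring and the γ-lactone together.

Labels C1–C20 are the briarane numbering of the target: C1 is the quaternary carbon, C5=C16 and C11=C20 are the methylenes, and C7–O–C19 is the lactone.

Assumption: the (S)-prolinol-ether benzamide gives the C1 configuration drawn in step 3. If the sense of induction is the opposite, the equally available (R)-auxiliary is used and nothing else changes.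

## Route

Step 1
Reactants: 1 5-bromo-2-methoxybenzoic acid; 2 (S)-2-(methoxymethyl)pyrrolidine (SMP)
Product: 4 (S)-SMP amide of 5-bromo-2-methoxybenzoic acid, via acid chloride 3 (not isolated)
Conditions: SOCl2, cat. DMF, toluene, 60 °C; then 2, Et3N, CH2Cl2, 0 °C
Reagents that add atoms: none
Why: Amide formation through the acid chloride (Schotten–Baumann type) attaches the proline-derived auxiliary that later controls C1 and creates no new stereocentre.

Step 2
Reactants: 4 (S)-SMP amide of 5-bromo-2-methoxybenzoic acid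
Product: 5 (S)-SMP amide of 2-methoxy-5-[(trimethylsilyl)methyl]benzoic acid
Conditions: Me3SiCH2MgCl, NiCl2(dppp) (3 mol %), THF, 40 °C
Reagents that add atoms: (trimethylsilyl)methylmagnesium chloride C[Si](C)(C)C[Mg]Cl
Why: Kumada–Corriu coupling works well for aryl bromides and the β-hydrogen-free silylmethyl Grignard while the hindered tertiary benzamide is left alone, and it places C20 as a benzylsilane that the next step turns into an allylsilane.

Step 3
Reactants: 5 (S)-SMP amide of 2-methoxy-5-[(trimethylsilyl)methyl]benzoic acid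
Product: 7 SMP 2-methoxy-1-methyl-5-[(trimethylsilyl)methyl]cyclohexa-2,5-diene-1-carboxamide (quaternary C1 as in the target), via potassium enolate 6 (not isolated)
Conditions: K, NH3(l)/THF, t-BuOH (1 equiv), −78 °C; piperylene; MeI, −78 °C
Reagents that add atoms: iodomethane CI
Why: Schultz asymmetric Birch reduction–alkylation: 1,4-reduction ipso/para to the amide gives the chelated potassium enolate 6, and MeI enters on the face away from the methoxymethyl arm, which sets the quaternary C1 and leaves the C10=C11 allylsilane and the C14 enol ether.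

Step 4
Reactants: 7 SMP 2-methoxy-1-methyl-5-[(trimethylsilyl)methyl]cyclohexa-2,5-diene-1-carboxamide
Product: 8 SMP 1-methyl-6-oxo-3-[(trimethylsilyl)methyl]cyclohex-2-ene-1-carboxamide (C14 ketone)
Conditions: 1 M HCl, THF, 0 °C
Reagents that add atoms: water O
Why: Mild acid hydrolysis of the enol ether is far faster than protodesilylation of the allylsilane, and the quaternary C1 prevents both conjugation of the C10=C11 bond and epimerisation.

Step 5
Reactants: 8 SMP 1-methyl-6-oxo-3-[(trimethylsilyl)methyl]cyclohex-2-ene-1-carboxamide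
Product: 9 6-hydroxy-1-methyl-3-[(trimethylsilyl)methyl]cyclohex-2-ene-1-carbaldehyde (C14-OH cis to the C2 aldehyde)
Conditions: Cp2Zr(H)Cl (3.5 equiv), THF, rt, 30 min; wet SiO2
Reagents that add atoms: water O
Why: Schwartz-reagent reduction (tertiary amide to aldehyde via a stable zirconated hemiaminal) also reduces the ketone, with hydride coming from the face opposite the bulky carboxamide so that C14–OH ends cis to C2 (C14 S), and the trisubstituted allylsilane is too hindered for hydrozirconation.

Step 6
Reactants: 10 but-3-yn-2-ol (racemic)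
Product: 12 (E)-4-chloro-3-[(trimethylsilyl)methyl]but-3-en-2-ol (Cl cis to the carbinol carbon), via alkenylmagnesium chelate 11 (not isolated)
Conditions: Me3SiCH2MgCl (2.5 equiv), CuI (10 mol %), Et2O, 0 °C to rt; NCS, THF, −30 °C
Reagents that add atoms: (trimethylsilyl)methylmagnesium chloride C[Si](C)(C)C[Mg]Cl; N-chlorosuccinimide O=C1CCC(=O)N1Cl
Why: Copper-catalysed anti-carbomagnesiation of a propargylic alkoxide puts the silylmethyl group on the internal carbon and magnesium on the terminal carbon cis to the alkoxide (chelate 11), and NCS chlorinates the alkenyl–Mg bond with retention, so one alkene isomer results (the racemic carbinol centre is erased in step 7).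

Step 7
Reactants: 12 (E)-4-chloro-3-[(trimethylsilyl)methyl]but-3-en-2-ol
Product: 13 (E)-4-chloro-3-[(trimethylsilyl)methyl]but-3-en-2-one
Conditions: MnO2, CH2Cl2, rt
Reagents that add atoms: none
Why: MnO2 oxidation of the allylic alcohol is neutral and touches neither the vinyl chloride nor the allylsilane.

Step 8
Reactants: 9 6-hydroxy-1-methyl-3-[(trimethylsilyl)methyl]cyclohex-2-ene-1-carbaldehyde; 13 (E)-4-chloro-3-[(trimethylsilyl)methyl]but-3-en-2-one
Product: 16 ring–west triol (C14-OH C2-OH C4-OH; 2,4-syn; C5=C6HCl; C16H2SiMe3), via boron enolate 14 (not isolated), via boron aldolate 15 (not isolated)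
Conditions: 13 (3 equiv), n-Bu2BOTf, i-Pr2NEt, CH2Cl2, −78 °C; 9; LiBH4, −78 °C; pH 7 buffer, MeOH
Reagents that add atoms: none
Why: Boron methyl-ketone aldol followed by in situ LiBH4 reduction of the chelated aldolate (aldol–reduction in the Narasaka–Prasad sense): Felkin–Anh attack anti to the C10 vinylic carbon, reinforced by a transient C14–O–boron chelate, sets C2 (S), and hydride delivery to the six-membered boron chelate gives the 2,4-syn diol and sets C4 (R), the hindered amine and low temperature sparing the β-chloroenone.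

Step 9
Reactants: 16 ring–west triol
Product: 17 ring–west triacetate (C2 C4 C14 acetates)
Conditions: Ac2O, DMAP, pyridine, 40 °C
Reagents that add atoms: acetic anhydride CC(=O)OC(C)=O
Why: DMAP-catalysed acetylation of all three secondary alcohols installs three of the four final acetates, so no protecting group is ever used, and no stereocentre is affected.

Step 10
Reactants: 18 pyruvaldehyde dimethyl acetal (1,1-dimethoxypropan-2-one)
Product: 19 3,3-dimethoxy-2-oxopropanal
Conditions: SeO2, dioxane (2 % H2O), cat. pyridine, 80 °C; distil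
Reagents that add atoms: selenium dioxide O=[Se]=O
Why: Riley oxidation converts the methyl ketone into the glyoxal, the acetal carbon being less prone to enolise, and delivers the C7–C8–C9 unit with its three carbonyl levels differentiated.

Step 11
Reactants: 17 ring–west triacetate; 19 3,3-dimethoxy-2-oxopropanal
Product: 21 tetraacetate C8 ketone C7 dimethyl acetal (11(20)-methylene in place), via C9 alcohol 20 (not isolated)
Conditions: BF3·OEt2, CH2Cl2, −78 °C; NaHCO3 work-up; crude 20: Ac2O, DMAP, pyridine, 0 °C
Reagents that add atoms: acetic anhydride CC(=O)OC(C)=O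
Why: Hosomi–Sakurai allylation (anti-SE2′): only the electron-rich ring allylsilane reacts (the other is deactivated by chlorine) and only at the aldehyde of 19, the new bond forms at C10 on the face anti to the large C2 side chain (C10 S), the open antiperiplanar transition state gives the C9/C10 syn relationship (C9 S), loss of silicon creates the 11(20)-methylene, and acetylation of crude 20 blocks acyloin shifts.

Step 12
Reactants: 22 (S)-4-benzyloxazolidin-2-one; 23 2-bromopropionyl bromide
Product: 24 (4S)-4-benzyl-3-(2-bromopropanoyl)oxazolidin-2-one (bromide epimers)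
Conditions: n-BuLi, THF, −78 °C; 23
Reagents that add atoms: none
Why: N-Acylation of the lithiated Evans oxazolidinone, in which the bromide-bearing carbon is a mixture that is erased on enolate formation.

Step 13
Reactants: 21 tetraacetate C8 ketone C7 dimethyl acetal; 24 (4S)-4-benzyl-3-(2-bromopropanoyl)oxazolidin-2-one
Product: 26 C8 tertiary alcohol carrying the C17 methyl and the C19 N-acyl oxazolidinone, via zinc enolate 25 (not isolated)
Conditions: Et2Zn, RhCl(PPh3)3 (5 mol %), THF, −20 to 0 °C; cold aq. NH4Cl
Reagents that add atoms: none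
Why: Proposed new method: rhodium-catalysed Et2Zn Reformatsky reactions of ketones and Sm- or Cr-Reformatsky reactions of chiral 2-bromoacyl oxazolidinones with aldehydes are the closest known types, and their combination should give the chelated (Z)-zinc enolate 25, whose benzyl group shields one face and so fixes C17 (R, alkylation sense), while the doubly α-oxygenated and therefore activated C8 ketone is attacked in the polar Felkin–Anh sense anti to the C9–OAc bond, which fixes C8 (R), esters, vinyl chloride and allylsilane being inert to Et2Zn at this temperature.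

Step 14
Reactants: 26 C8 tertiary alcohol carrying the C17 methyl and the C19 N-acyl oxazolidinone
Product: 27 C7 aldehyde
Conditions: LiBF4, MeCN/H2O (98:2), 50 °C
Reagents that add atoms: water O
Why: Lewis-acid-assisted acetal hydrolysis is mild enough for the acetates, the imide and the chlorine-deactivated allylsilane, and the aldehyde has no α-hydrogen so C8 cannot epimerise.

Step 15
Reactants: 27 C7 aldehyde
Product: 28 C7 aldehyde bearing the allylic gem-bromochloride C5(=C16H2)–C6HBrCl
Conditions: NBS, CH2Cl2, −78 °C, dark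
Reagents that add atoms: N-bromosuccinimide O=C1CCC(=O)N1Br
Why: Electrophilic bromodesilylation (SE2′): Br+ attacks the chlorine-bearing alkene carbon because the β-silyl cation is by far the best stabilised, so the allylsilane outruns the 11(20)-methylene, and the new C6 centre (Br/Cl mixture) is erased in step 16.

Step 16
Reactants: 28 C7 aldehyde bearing the allylic gem-bromochloride
Product: 31 target CNP0186618.1, via allylchromium 29 (not isolated), via chromium alkoxide 30 (not isolated)
Conditions: CrCl2 (6 equiv), 4 Å MS, THF, 2 mM, syringe pump 10 h, rt; aq. NaHCO3/serine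
Reagents that add atoms: none
Why: Proposed new method: Cr(II) reduces only the C–Br bond of the allylic gem-bromochloride to a γ-chloroallylchromium(III) species (Takai-type chloroallylation is the closest known type, and Cr-mediated allyl halide–aldehyde closure of ten-membered carbocycles is also known), which adds through its chlorine-bearing carbon to the C7 aldehyde in a closed chair with Cl (trans to CH2Cr) and C8 both equatorial, giving the 6,7-anti chlorohydrin (C6 S) and, by polar Felkin–Anh attack anti to the C8–O bond with the smaller C17 branch next to the trajectory, C7 (R), after which the chromium alkoxide attacks the activated N-acyl oxazolidinone five atoms away so that the ten-membered ring and the γ-lactone form in the same flask without touching C8, C17 or the acetates.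

## Compound list
1 | 5-bromo-2-methoxybenzoic acid | COc1ccc(Br)cc1C(=O)O | starting material
2 | (S)-2-(methoxymethyl)pyrrolidine (SMP) | COC[C@@H]1CCCN1 | starting material
3 | 5-bromo-2-methoxybenzoyl chloride | COc1ccc(Br)cc1C(=O)Cl | intermediate
4 | (S)-SMP amide of 5-bromo-2-methoxybenzoic acid | COC[C@@H]1CCCN1C(=O)c1cc(Br)ccc1OC | intermediate
5 | (S)-SMP amide of 2-methoxy-5-[(trimethylsilyl)methyl]benzoic acid | COC[C@@H]1CCCN1C(=O)c1cc(C[Si](C)(C)C)ccc1OC | intermediate
6 | potassium amide enolate of the 1,4-dihydroarene | COC[C@@H]1CCCN1C([O-])=C1C=C(C[Si](C)(C)C)CC=C1OC.[K+] | intermediate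
7 | SMP 2-methoxy-1-methyl-5-[(trimethylsilyl)methyl]cyclohexa-2,5-diene-1-carboxamide, C1 as in target | C[Si](C)(C)CC1=C[C@@](C)(C(=O)N2CCC[C@H]2COC)C(OC)=CC1 | intermediate
8 | SMP 1-methyl-6-oxo-3-[(trimethylsilyl)methyl]cyclohex-2-ene-1-carboxamide | C[Si](C)(C)CC1=C[C@@](C)(C(=O)N2CCC[C@H]2COC)C(=O)CC1 | intermediate
9 | 6-hydroxy-1-methyl-3-[(trimethylsilyl)methyl]cyclohex-2-ene-1-carbaldehyde, OH cis to CHO | C[Si](C)(C)CC1=C[C@@](C)(C=O)[C@@H](O)CC1 | intermediate
10 | but-3-yn-2-ol (racemic) | CC(O)C#C | starting material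
11 | alkenylmagnesium alkoxide chelate | CC(O[Mg]Cl)/C(=C\[Mg]Cl)C[Si](C)(C)C | intermediate
12 | (E)-4-chloro-3-[(trimethylsilyl)methyl]but-3-en-2-ol | CC(O)/C(=C\Cl)C[Si](C)(C)C | intermediate
13 | (E)-4-chloro-3-[(trimethylsilyl)methyl]but-3-en-2-one | CC(=O)/C(=C\Cl)C[Si](C)(C)C | intermediate
14 | dibutylboron enolate of 13 | C=C(OB(CCCC)CCCC)/C(=C\Cl)C[Si](C)(C)C | intermediate
15 | boron aldolate (C2–O–BBu2, C4 ketone) | C[Si](C)(C)CC1=C[C@@](C)([C@@H](OB(CCCC)CCCC)CC(=O)/C(=C\Cl)C[Si](C)(C)C)[C@@H](O)CC1 | intermediate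
16 | ring–west triol, C1 C2 C4 C14 as in target | C[Si](C)(C)CC1=C[C@@](C)([C@@H](O)C[C@@H](O)/C(=C\Cl)C[Si](C)(C)C)[C@@H](O)CC1 | intermediate
17 | ring–west triacetate | C[Si](C)(C)CC1=C[C@@](C)([C@@H](OC(C)=O)C[C@@H](OC(C)=O)/C(=C\Cl)C[Si](C)(C)C)[C@@H](OC(C)=O)CC1 | intermediate
18 | pyruvaldehyde dimethyl acetal | CC(=O)C(OC)OC | starting material
19 | 3,3-dimethoxy-2-oxopropanal | COC(OC)C(=O)C=O | intermediate
20 | C9 alcohol (Sakurai adduct), C9 C10 as in target | C=C1CC[C@H](OC(C)=O)[C@](C)([C@@H](OC(C)=O)C[C@@H](OC(C)=O)/C(=C\Cl)C[Si](C)(C)C)[C@H]1[C@H](O)C(=O)C(OC)OC | intermediate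
21 | tetraacetate C8 ketone C7 dimethyl acetal | C=C1CC[C@H](OC(C)=O)[C@](C)([C@@H](OC(C)=O)C[C@@H](OC(C)=O)/C(=C\Cl)C[Si](C)(C)C)[C@H]1[C@H](OC(C)=O)C(=O)C(OC)OC | intermediate
22 | (S)-4-benzyloxazolidin-2-one | O=C1N[C@@H](Cc2ccccc2)CO1 | starting material
23 | 2-bromopropionyl bromide | CC(Br)C(=O)Br | starting material
24 | (4S)-4-benzyl-3-(2-bromopropanoyl)oxazolidin-2-one | CC(Br)C(=O)N1[C@@H](Cc2ccccc2)COC1=O | intermediate
25 | (Z)-ethylzinc enolate of the propionyl imide | C/C=C(\O[Zn]CC)N1[C@@H](Cc2ccccc2)COC1=O | intermediate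
26 | Reformatsky adduct, C8 C17 as in target | C=C1CC[C@H](OC(C)=O)[C@](C)([C@@H](OC(C)=O)C[C@@H](OC(C)=O)/C(=C\Cl)C[Si](C)(C)C)[C@H]1[C@H](OC(C)=O)[C@@](O)(C(OC)OC)[C@@H](C)C(=O)N1[C@@H](Cc2ccccc2)COC1=O | intermediate
27 | C7 aldehyde | C=C1CC[C@H](OC(C)=O)[C@](C)([C@@H](OC(C)=O)C[C@@H](OC(C)=O)/C(=C\Cl)C[Si](C)(C)C)[C@H]1[C@H](OC(C)=O)[C@@](O)(C=O)[C@@H](C)C(=O)N1[C@@H](Cc2ccccc2)COC1=O | intermediate
28 | C7 aldehyde with allylic gem-bromochloride (C6 epimers) | C=C1CC[C@H](OC(C)=O)[C@](C)([C@@H](OC(C)=O)C[C@@H](OC(C)=O)C(=C)C(Cl)Br)[C@H]1[C@H](OC(C)=O)[C@@](O)(C=O)[C@@H](C)C(=O)N1[C@@H](Cc2ccccc2)COC1=O | intermediate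
29 | γ-chloroallylchromium(III) aldehyde | C=C1CC[C@H](OC(C)=O)[C@](C)([C@@H](OC(C)=O)C[C@@H](OC(C)=O)/C(=C\Cl)C[Cr](Cl)Cl)[C@H]1[C@H](OC(C)=O)[C@@](O)(C=O)[C@@H](C)C(=O)N1[C@@H](Cc2ccccc2)COC1=O | intermediate
30 | ten-membered C7 chromium alkoxide, imide still attached | C=C1CC[C@H](OC(C)=O)[C@]2(C)[C@@H](OC(C)=O)C[C@@H](OC(C)=O)C(=C)[C@H](Cl)[C@H](O[Cr](Cl)Cl)[C@@](O)([C@@H](C)C(=O)N3[C@@H](Cc4ccccc4)COC3=O)[C@@H](OC(C)=O)[C@@H]12 | intermediate
31 | CNP0186618.1, (1R,2S,4R,6S,7R,8R,9S,10S,14S,17R) | C=C1CC[C@H](OC(C)=O)[C@]2(C)[C@@H](OC(C)=O)C[C@@H](OC(C)=O)C(=C)[C@H](Cl)[C@@H]3OC(=O)[C@H](C)[C@@]3(O)[C@@H](OC(C)=O)[C@@H]12 | target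

## Step count and weak points
Total step count: 16.
Longest linear sequence: 12 steps (1, 2, 3, 4, 5, 8, 9, 11, 13, 14, 15, 16).

**Step 16.** The risks are the closure of a ten-membered ring, further reduction of the product's allylic chloride by excess Cr(II), and the geometry of the allylchromium. The fallback sets out from 26 and comes back at 31.
- NBS on 26 gives the acetal-protected allylic gem-bromochloride F1.
- Base-free palladium-catalysed borylation with B2pin2 replaces bromide at the CH2 terminus. This gives the γ-chloroallyl pinacolboronate F2, with Cl trans to CH2B.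
- LiBF4 in wet acetonitrile frees the aldehyde.
- The boronate aldehyde F3 closes on gentle warming by intramolecular allylboration. The closed chair is stereospecific for the anti chlorohydrin, and no reductant is present.
- A trace of DMAP completes lactonisation to 31.

**Step 13.** The risks are the hindered ketone, possible C9-to-C8 acetyl migration in the zinc alkoxide, and the untested combination of auxiliary and ketone. The fallback sets out from 21 and comes back at 31, and it closes the lactone last.
- The acetal of 21 is hydrolysed to the keto aldehyde F4.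
- NBS gives the allylic gem-bromochloride keto aldehyde F5.
- CrCl2 closes only the ten-membered ring, because the aldehyde reacts and the ketone does not. The product is the 7-hydroxy-8-ketone F6.
- 2-Bromopropionyl bromide and pyridine give the C7 2-bromopropionate F7.
- SmI2 at −78 °C runs an intramolecular Reformatsky reaction. The tether from C7–O delivers C17 to C8 so that C6 and C9 end trans on the new lactone. C17 settles with its methyl trans to C9, giving 31.

**Step 8.** The risks are enolisation and 1,2-reduction of a β-chlorovinyl ketone. The fallback sets out from 9 and comes back at 16.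
- The same aldol–reduction is run with the robust 4-(trimethylsilyl)but-3-yn-2-one and gives the propargylic triol F8.
- K2CO3 in methanol gives the terminal alkyne triol F9.
- The copper-catalysed carbomagnesiation with Me3SiCH2MgCl and the NCS quench of step 6 are then run on F9, directed by the C4 alkoxide, and give 16.

## Further compounds
F1 | step 16 | acetal-protected allylic gem-bromochloride | C=C1CC[C@H](OC(C)=O)[C@](C)([C@@H](OC(C)=O)C[C@@H](OC(C)=O)C(=C)C(Cl)Br)[C@H]1[C@H](OC(C)=O)[C@@](O)(C(OC)OC)[C@@H](C)C(=O)N1[C@@H](Cc2ccccc2)COC1=O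
F2 | step 16 | γ-chloroallyl pinacolboronate acetal | C=C1CC[C@H](OC(C)=O)[C@](C)([C@@H](OC(C)=O)C[C@@H](OC(C)=O)/C(=C\Cl)CB2OC(C)(C)C(C)(C)O2)[C@H]1[C@H](OC(C)=O)[C@@](O)(C(OC)OC)[C@@H](C)C(=O)N1[C@@H](Cc2ccccc2)COC1=O
F3 | step 16 | γ-chloroallyl pinacolboronate aldehyde | C=C1CC[C@H](OC(C)=O)[C@](C)([C@@H](OC(C)=O)C[C@@H](OC(C)=O)/C(=C\Cl)CB2OC(C)(C)C(C)(C)O2)[C@H]1[C@H](OC(C)=O)[C@@](O)(C=O)[C@@H](C)C(=O)N1[C@@H](Cc2ccccc2)COC1=O
F4 | step 13 | C8 keto C7 aldehyde allylsilane | C=C1CC[C@H](OC(C)=O)[C@](C)([C@@H](OC(C)=O)C[C@@H](OC(C)=O)/C(=C\Cl)C[Si](C)(C)C)[C@H]1[C@H](OC(C)=O)C(=O)C=O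
F5 | step 13 | C8 keto C7 aldehyde allylic gem-bromochloride | C=C1CC[C@H](OC(C)=O)[C@](C)([C@@H](OC(C)=O)C[C@@H](OC(C)=O)C(=C)C(Cl)Br)[C@H]1[C@H](OC(C)=O)C(=O)C=O
F6 | step 13 | ten-membered 6-chloro-7-hydroxy-8-ketone | C=C1CC[C@H](OC(C)=O)[C@]2(C)[C@@H](OC(C)=O)C[C@@H](OC(C)=O)C(=C)[C@H](Cl)[C@H](O)C(=O)[C@@H](OC(C)=O)[C@@H]12
F7 | step 13 | C7 2-bromopropionate of F6 | C=C1CC[C@H](OC(C)=O)[C@]2(C)[C@@H](OC(C)=O)C[C@@H](OC(C)=O)C(=C)[C@H](Cl)[C@H](OC(=O)C(C)Br)C(=O)[C@@H](OC(C)=O)[C@@H]12
F8 | step 8 | propargylic triol with silylated alkyne | C[Si](C)(C)CC1=C[C@@](C)([C@@H](O)C[C@@H](O)C#C[Si](C)(C)C)[C@@H](O)CC1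
F9 | step 8 | propargylic triol with terminal alkyne | C[Si](C)(C)CC1=C[C@@](C)([C@@H](O)C[C@@H](O)C#C)[C@@H](O)CC1
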